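As the chemist with one flask left to charge, I had to choose between epsilon, with free catalyst at 7.50 % of the substrate for 6.0 h, and zeta, with 15.0 % for 2.0 h.

| flask | substrate | free catalyst | remark | time |
|---|---|---|---|---|
| east | 20 mM | 1.3 mM | run made earlier |  |
| west | 20 mM | 2 mM | run made earlier |  |
| south | 20 mM | 3.5 mM | run made earlier |  |
| epsilon | 20 mM | 1.5 mM |  | 6.0 h |
| zeta | 20 mM | 3.0 mM |  | 2.0 h |

| run | time / min | product / % | substrate / % |
|---|---|---|---|
| east | 10.0 | 1.2 | 95.1 |
| east | 20.0 | 2.1 | 93.4 |
| east | 30.0 | 2.9 | 90.2 |
| east | 60.0 | 6.1 | 88.4 |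
| east | 120 | 6.8 | 84.3 |
| west | 25.0 | 3.3 | 89.0 |
| west | 50.0 | 7.6 | 84.2 |
| west | 80.0 | 10.8 | 79.8 |
| west | 90.0 | 10.6 | 78.4 |
| west | 120 | 15.8 | 75.4 |
| south | 10.0 | 0.9 | 84.8 |
| south | 20.0 | 2.4 | 81.3 |
| south | 30.0 | 7.9 | 76.8 |
| south | 60.0 | 14.2 | 70.0 |
| south | 120 | 24.7 | 59.5 |

(scatter of a reading: 1 percentage point)

* the winner by amount of product, in percent of the substrate charged; "neither" if no more than 2 percentage points parts them (epsilon / zeta / neither)
* how much product is there at the end, in percent of the substrate charged: epsilon
* how much product is there at the end, in percent of the substrate charged: zeta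

- reactions considered so far: substrate + free catalyst -> catalyst intermediate A; catalyst intermediate A <-> catalyst intermediate B; catalyst intermediate B -> free catalyst + product; catalyst intermediate B -> spent catalyst

I counted turnovers. Pooling the last readings of the three runs at 120 min gave 1.39, the turnover number, meaning product formed per catalyst charged, both as fractions of the substrate charged. Since those runs held the same substrate charge as zeta, I reckoned zeta at 20.9 %. Epsilon has half that catalyst, so to match zeta it needed 2.78 turnovers.

Would its catalyst last that long? East and south pooled gave 0.846 turnovers by 60.0 min and 1.31 by 120 min, so the second equal stretch added 0.467, a ratio of 0.552. If every stretch kept that ratio, the sum would reach 1.89 turnovers, fewer than needed. That estimate put epsilon near 14.2 %, behind zeta by 6.7 percentage points, wider than the margin of 2 points. I chose zeta.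

The forecast also named zeta, with 16.5 % for epsilon and 21.5 % for zeta, on “a limiting turnover number of about 2.1 to 2.5”.

The flasks gave 17.7 % in epsilon and 21.8 % in zeta, so zeta won.

    substrate + free catalyst → catalyst intermediate A (k = 0.160 L mol⁻¹ s⁻¹)
    catalyst intermediate A ⇌ catalyst intermediate B (K = 2.10, k = 6.60 × 10⁻⁴ s⁻¹)
    catalyst intermediate B → free catalyst + product (k = 0.00240 s⁻¹)
    catalyst intermediate B → spent catalyst (k = 9.50 × 10⁻⁴ s⁻¹)

Zeta made 1.45 turnovers and epsilon 2.36, fewer than the 2.78 it needed but more than the 1.89 I had summed. My count carried no substrate term, and zeta stood at the same 20 mM as the earlier runs. The neighbouring flask is zeta with 12 mM of substrate, which lifts the catalyst to 25.0 % of the substrate charged. The same count reckons 34.8 % product there. That neighbouring flask gave 32.6 %, which is 1.31 turnovers, fewer than in zeta.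

The runs come from a simulation on assumed constants, and the scatter is random.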